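**Retrosynthetic overview**
1. Glycyrdione A (ring A = 4-hydroxy-3-prenylphenyl, ring B = 2,4-dihydroxy-5-prenylphenyl, prenyl = 3-methylbut-2-en-1-yl) is cut between the ring A carbonyl carbon and the central CH2; the ring A aroyl group is delivered from O2 of ring B to the acetyl carbon (Baker-Venkataraman O-to-C acyl shift).
2. Both C-prenyl groups (C3 of ring A, C5 of ring B) go back to O-(1,1-dimethylallyl) ethers on O4 of each ring (aromatic Claisen rearrangement), run in the same flask before the acyl shift.
3. Enabling feature: the phenolic oxygen on C2 of ring B, ortho to the ketone. As an aroyl ester it holds the ring A carbonyl five atoms from the acetyl carbon (six-membered transition state), removes the O2-H to ketone chelate so that the ring B shift should go to C5 and not C3, and is returned as the free C2 hydroxyl. Each prenyl carbon sits ortho to a phenolic oxygen, the mark of a [3,3] shift.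
4. The ester comes from DCC coupling of 4-(1,1-dimethylpropargyloxy)benzoic acid with 2-hydroxy-4-(1,1-dimethylpropargyloxy)acetophenone, followed by one Lindlar semi-hydrogenation of both alkynes.
5. No ring is formed: both benzene rings are bought (methyl 4-hydroxybenzoate, 2,4-dihydroxyacetophenone), and no protecting group is used.

Key step: step 6

Remark: the target is drawn as the diketo tautomer; it should exist largely as the hydrogen-bonded enol, which is the same compound.

**Route**

Step 1
Reactants: 1 methyl 4-hydroxybenzoate; 2 3-chloro-3-methylbut-1-yne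
Product: 3 methyl 4-(2-methylbut-3-yn-2-yloxy)benzoate
Conditions: K2CO3, KI (cat.), CuI (cat.), acetone, 60 °C
Reagents that add atoms: none
Why: Copper-assisted O-alkylation of a phenoxide by a tertiary propargylic chloride is the standard entry to aryl 1,1-dimethylpropargyl ethers.

Step 2
Reactants: 3 methyl 4-(2-methylbut-3-yn-2-yloxy)benzoate
Product: 4 4-(2-methylbut-3-yn-2-yloxy)benzoic acid
Conditions: LiOH·H2O, THF/MeOH/H2O, rt; then 1 M HCl, 0 °C, to pH 3
Reagents that add atoms: lithium hydroxide, [Li+].[OH-]
Why: Saponification of a methyl ester; the tertiary propargyl aryl ether and the terminal alkyne should tolerate aqueous base and brief cold dilute acid.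

Step 3
Reactants: 5 1-(2,4-dihydroxyphenyl)ethanone (2,4-dihydroxyacetophenone); 2 3-chloro-3-methylbut-1-yne
Product: 6 1-[2-hydroxy-4-(2-methylbut-3-yn-2-yloxy)phenyl]ethanone
Conditions: K2CO3, KI (cat.), CuI (cat.), acetone, 60 °C
Reagents that add atoms: none
Why: The same copper-assisted O-alkylation should be selective for O4, because the C2 hydroxyl is hydrogen-bonded to the ketone and the C4 hydroxyl is the more acidic and nucleophilic one.

Step 4
Reactants: 4 4-(2-methylbut-3-yn-2-yloxy)benzoic acid; 6 1-[2-hydroxy-4-(2-methylbut-3-yn-2-yloxy)phenyl]ethanone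
Product: 7 2-acetyl-5-(2-methylbut-3-yn-2-yloxy)phenyl 4-(2-methylbut-3-yn-2-yloxy)benzoate
Conditions: DCC, DMAP (cat.), CH2Cl2, 0 °C to rt
Reagents that add atoms: none
Why: Steglich esterification, in which DMAP relays the acyl group as an acylpyridinium ion to the hydrogen-bonded C2 phenol under neutral conditions.

Step 5
Reactants: 7 2-acetyl-5-(2-methylbut-3-yn-2-yloxy)phenyl 4-(2-methylbut-3-yn-2-yloxy)benzoate
Product: 8 2-acetyl-5-(2-methylbut-3-en-2-yloxy)phenyl 4-(2-methylbut-3-en-2-yloxy)benzoate
Conditions: H2 (1 atm), Pd on CaCO3 poisoned with Pb(OAc)2 (Lindlar catalyst), quinoline, EtOAc, rt, stopped after uptake of 2 equiv of H2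
Reagents that add atoms: none
Why: Lindlar semi-hydrogenation should stop both terminal alkynes at the alkene and leave the aryl ester and the ketone untouched.

Step 6
Reactants: 8 2-acetyl-5-(2-methylbut-3-en-2-yloxy)phenyl 4-(2-methylbut-3-en-2-yloxy)benzoate
Product: 10 glycyrdione A, via diphenol ester 9 (not isolated)
Conditions: degassed o-xylene, 145 °C (sealed tube); then THF, LiN(SiMe3)2 (4.5 equiv), −20 °C to rt; then 1 M HCl to pH 5, 0 °C
Reagents that add atoms: none
Why: Heating should trigger two aromatic Claisen rearrangements ([3,3] shifts through chair transition states, then enolization of the ortho-dienones) that turn each O-(1,1-dimethylallyl) ether into a free phenol with a prenyl group on the neighbouring ring carbon, giving diphenol ester 9. LiN(SiMe3)2 should then form the trianion of 9, whose acetyl enolate carbon attacks the ring A ester carbonyl held on O2 of ring B through a six-membered cyclic tetrahedral alkoxide (6-exo-trig attack; this transient ring reopens by loss of the ring B phenoxide), which is the Baker-Venkataraman O-to-C acyl shift that forms the CH2-C(=O) bond of the 1,3-diketone. The closest known reactions are the thermal rearrangement of aryl 1,1-dimethylallyl ethers to ortho-prenylphenols and the C-aroylation of lithium polyanions of unprotected hydroxyacetophenones. No ring of the target is closed and no stereocentre is formed. The selectivity needed is migration to C5 and not C3 on ring B, which the acylated O2 should secure because there is no hydrogen-bonded chelate to the ketone (the bond fixation that sends allyl groups to C3 in chelated 2-hydroxy-4-allyloxyacetophenones, whereas 2-O-blocked analogues are known to go to C5) and C3 is flanked by two oxygen substituents; on ring A the two ortho carbons are equivalent. The order heat then base is essential, and C-acylation should win over reversible phenoxide-to-phenoxide acyl transfer because only the β-diketonate forms irreversibly.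

**Compound list**
1 | methyl 4-hydroxybenzoate | COC(=O)c1ccc(O)cc1 | starting material
2 | 3-chloro-3-methylbut-1-yne | CC(C)(Cl)C#C | starting material
3 | methyl 4-(2-methylbut-3-yn-2-yloxy)benzoate | COC(=O)c1ccc(OC(C)(C)C#C)cc1 | intermediate
4 | 4-(2-methylbut-3-yn-2-yloxy)benzoic acid | OC(=O)c1ccc(OC(C)(C)C#C)cc1 | intermediate
5 | 1-(2,4-dihydroxyphenyl)ethanone (2,4-dihydroxyacetophenone) | CC(=O)c1ccc(O)cc1O | starting material
6 | 1-[2-hydroxy-4-(2-methylbut-3-yn-2-yloxy)phenyl]ethanone | CC(=O)c1ccc(OC(C)(C)C#C)cc1O | intermediate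
7 | 2-acetyl-5-(2-methylbut-3-yn-2-yloxy)phenyl 4-(2-methylbut-3-yn-2-yloxy)benzoate | CC(=O)c1ccc(OC(C)(C)C#C)cc1OC(=O)c1ccc(OC(C)(C)C#C)cc1 | intermediate
8 | 2-acetyl-5-(2-methylbut-3-en-2-yloxy)phenyl 4-(2-methylbut-3-en-2-yloxy)benzoate | CC(=O)c1ccc(OC(C)(C)C=C)cc1OC(=O)c1ccc(OC(C)(C)C=C)cc1 | intermediate
9 | 2-acetyl-5-hydroxy-4-(3-methylbut-2-en-1-yl)phenyl 4-hydroxy-3-(3-methylbut-2-en-1-yl)benzoate | CC(=O)c1cc(CC=C(C)C)c(O)cc1OC(=O)c1ccc(O)c(CC=C(C)C)c1 | intermediate
10 | glycyrdione A, 1-[2,4-dihydroxy-5-(3-methylbut-2-en-1-yl)phenyl]-3-[4-hydroxy-3-(3-methylbut-2-en-1-yl)phenyl]propane-1,3-dione | CC(C)=CCc1cc(C(=O)CC(=O)c2cc(CC=C(C)C)c(O)cc2O)ccc1O | target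

**Count**
Total steps: 6. Longest linear sequence: 5 steps (steps 1, 2, 4, 5, 6).

**Steps most likely to fail**

Step 6. Two processes may go wrong. The ring B allyl shift may go partly to C3 instead of C5. The acyl shift may stall because the ring A phenoxide lowers the electrophilicity of the ester carbonyl, leaving phenoxide-to-phenoxide acyl scrambling to take over. The fallback gives up the one-flask cascade and joins two separately prenylated, protected halves by a crossed Claisen condensation; it sets out from compounds 1 and 5 and comes back at compound 10. Compound 1 would be C-prenylated ortho to the phenol as its sodium phenoxide in a non-polar medium (NaH, prenyl bromide, toluene, rt) to give methyl 4-hydroxy-3-(3-methylbut-2-en-1-yl)benzoate F1, which would be protected (MOMCl, iPr2NEt, CH2Cl2) as methyl 4-(methoxymethoxy)-3-(3-methylbut-2-en-1-yl)benzoate F2. Compound 5 would be prenylated at C5 by Friedel-Crafts alkylation (2-methylbut-3-en-2-ol, BF3·OEt2, dioxane, rt; the C3 isomer removed by chromatography) to give 1-[2,4-dihydroxy-5-(3-methylbut-2-en-1-yl)phenyl]ethanone F3, and both phenols protected (NaH, MOMCl, DMF) to give 1-[2,4-bis(methoxymethoxy)-5-(3-methylbut-2-en-1-yl)phenyl]ethanone F4. The sodium enolate of F4 would be condensed with F2 (NaH, THF, reflux) to give 1-[2,4-bis(methoxymethoxy)-5-(3-methylbut-2-en-1-yl)phenyl]-3-[4-(methoxymethoxy)-3-(3-methylbut-2-en-1-yl)phenyl]propane-1,3-dione F5. Mild acetal cleavage (dilute HCl in MeOH, rt, kept short to avoid chroman and flavone formation) should then give 10.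

Step 5. Over-reduction of one or both terminal alkenes to 1,1-dimethylpropyl ethers (inert in the Claisen step), or uneven reduction of the two alkynes, may give mixtures that are hard to separate. The fallback avoids alkynes altogether by installing the 1,1-dimethylallyl ethers directly through zerovalent palladium catalysed decarboxylative O-allylation; it sets out from compounds 1 and 5 and comes back at compound 8. Compound 1 with tert-butyl 2-methylbut-3-en-2-yl carbonate (CC(C)(C)OC(=O)OC(C)(C)C=C) and Pd(PPh3)4 in THF at 0 °C should give the branched (kinetic) ether methyl 4-(2-methylbut-3-en-2-yloxy)benzoate F6. Saponification (LiOH, THF/H2O, rt; citric acid to pH 5) would give 4-(2-methylbut-3-en-2-yloxy)benzoic acid F7. The same allylation of compound 5, selective for the unchelated O4, should give 1-[2-hydroxy-4-(2-methylbut-3-en-2-yloxy)phenyl]ethanone F8. Coupling of F7 with F8 (DCC, DMAP, CH2Cl2, 0 °C to rt) would give 8.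

Step 4. Acylation of the hydrogen-bonded C2 phenol may be slow enough that the O-acylisourea rearranges to the unreactive N-acylurea. The fallback separates activation from acylation and uses a preformed phenoxide; it sets out from compounds 4 and 6 and comes back at compound 7. Acid 4 would be converted under neutral conditions (1-chloro-N,N,2-trimethylprop-1-en-1-amine, CH2Cl2, 0 °C) into 4-(2-methylbut-3-yn-2-yloxy)benzoyl chloride F9. F9 would be added to the sodium phenoxide of 6 (NaH, 1.0 equiv, THF, 0 °C) to give 7.

**Further compounds**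
F1 | step 6 | methyl 4-hydroxy-3-(3-methylbut-2-en-1-yl)benzoate | COC(=O)c1ccc(O)c(CC=C(C)C)c1
F2 | step 6 | methyl 4-(methoxymethoxy)-3-(3-methylbut-2-en-1-yl)benzoate | COCOc1ccc(cc1CC=C(C)C)C(=O)OC
F3 | step 6 | 1-[2,4-dihydroxy-5-(3-methylbut-2-en-1-yl)phenyl]ethanone | CC(=O)c1cc(CC=C(C)C)c(O)cc1O
F4 | step 6 | 1-[2,4-bis(methoxymethoxy)-5-(3-methylbut-2-en-1-yl)phenyl]ethanone | CC(=O)c1cc(CC=C(C)C)c(OCOC)cc1OCOC
F5 | step 6 | 1-[2,4-bis(methoxymethoxy)-5-(3-methylbut-2-en-1-yl)phenyl]-3-[4-(methoxymethoxy)-3-(3-methylbut-2-en-1-yl)phenyl]propane-1,3-dione | COCOc1ccc(cc1CC=C(C)C)C(=O)CC(=O)c1cc(CC=C(C)C)c(OCOC)cc1OCOC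
F6 | step 5 | methyl 4-(2-methylbut-3-en-2-yloxy)benzoate | COC(=O)c1ccc(OC(C)(C)C=C)cc1
F7 | step 5 | 4-(2-methylbut-3-en-2-yloxy)benzoic acid | OC(=O)c1ccc(OC(C)(C)C=C)cc1
F8 | step 5 | 1-[2-hydroxy-4-(2-methylbut-3-en-2-yloxy)phenyl]ethanone | CC(=O)c1ccc(OC(C)(C)C=C)cc1O
F9 | step 4 | 4-(2-methylbut-3-yn-2-yloxy)benzoyl chloride | ClC(=O)c1ccc(OC(C)(C)C#C)cc1
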